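**Retrosynthetic overview**
- Target 14 comes from acid 13 by exchange of the C2 carboxyl group for bromine. The C3 chlorine comes from electrophilic chlorination of indole-2-ester 11, and 11 comes from indoline 9 by Boc removal and dehydrogenation.
- Indoline 9 is cut at N1–C7a and C3–C3a in one operation, giving 3,6-dibromobenzyne (released from silyl triflate 6) and Boc-dehydroalanine methyl ester 7.
- Silyl triflate 6 comes from 2,5-dibromophenol 1 by O-silylation, ortho-lithiation with O-to-C silyl shift, and triflation.
- Feature used: the bromines at C4 and C7 of the benzo ring sit on either side of the C3a–C7a fusion bond, so the aryne spanning these two carbons is symmetric and N1 and C3 can be attached without a regiochemical question. The C2 ester is the handle for the last bromine.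
- Ring order: the benzene ring is bought; the five-membered nitrogen ring is the only ring formed (step 4).

Key step: step 4

Assumption: the indoline C2 centre is formed racemic, which is acceptable because the target is achiral and C2 becomes sp2 in step 6.

**Route**

Step 1
Reactants: 1 2,5-dibromophenol
Product: 2 (2,5-dibromophenoxy)trimethylsilane
Conditions: (Me3Si)2NH (0.75 equiv), THF, 70 °C; concentrate
Reagents that add atoms: hexamethyldisilazane, C[Si](C)(C)N[Si](C)(C)C
Why: O-silylation of an acidic phenol with a disilazane, in which ammonia is the only by-product, so the ether should be obtained clean by evaporation.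

Step 2
Reactants: 2 (2,5-dibromophenoxy)trimethylsilane
Product: 5 3,6-dibromo-2-(trimethylsilyl)phenol, via aryllithium 3 (not isolated), via lithium phenoxide 4 (not isolated)
Conditions: LiN(iPr)2 (1.15 equiv), THF, −78 °C; NH4Cl aq, −78 → 23 °C
Reagents that add atoms: lithium diisopropylamide, [Li+].CC(C)[N-]C(C)C (its lithium is carried only by the non-isolated 3 and 4; no atom other than hydrogen reaches 5)
Why: Directed ortho-lithiation followed by anionic 1,3 O-to-C silyl migration (retro-Brook rearrangement), in which the amide base removes the most acidic ring hydrogen (between the silyloxy group and bromine) without bromine–lithium exchange and the irreversible silyl shift to the phenoxide should outrun LiBr loss at −78 °C.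

Step 3
Reactants: 5 3,6-dibromo-2-(trimethylsilyl)phenol
Product: 6 3,6-dibromo-2-(trimethylsilyl)phenyl trifluoromethanesulfonate
Conditions: Tf2O (1.2 equiv), pyridine (2 equiv), CH2Cl2, 0 °C
Reagents that add atoms: trifluoromethanesulfonic anhydride, O=S(=O)(OS(=O)(=O)C(F)(F)F)C(F)(F)F
Why: O-sulfonylation of a phenol with triflic anhydride and pyridine, the usual last step towards an ortho-silylaryl triflate, under which the aryl–silicon and aryl–bromine bonds are inert.

Step 4
Reactants: 6 3,6-dibromo-2-(trimethylsilyl)phenyl trifluoromethanesulfonate; 7 methyl 2-[(tert-butoxycarbonyl)amino]acrylate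
Product: 9 1-tert-butyl 2-methyl 4,7-dibromoindoline-1,2-dicarboxylate (racemic), via 3,6-dibromobenzyne 8 (not isolated)
Conditions: 7 (1.0 equiv), [Bu4N][Ph3SiF2] (2.0 equiv), THF (dilute), 23 °C; slow addition of 6 (1.5 equiv)
Reagents that add atoms: none
Why: Fluoride from [Bu4N][Ph3SiF2] attacks the silicon of 6 and the developing aryl anion expels the ortho triflate, a much better leaving group than the bromide on its other side, to give aryne 8; the carbamate nitrogen of 7 then adds to one aryne carbon (N1–C7a), the aryl anion so formed adds to the CH2 terminus of the acrylate (C3–C3a), and the ester enolate is protonated at C2 by the N–H of a further molecule of 7. The closest known reaction type is the fluoride-induced annulation of arynes with N-carbamoyl dehydroalanine esters, which gives indoline-2-carboxylates. The five-membered ring is closed in the 5-endo-trig mode by conjugate addition of the aryl anion to the enamide acceptor held next to it. The only new stereocentre, C2, is set by uncontrolled protonation of a planar enolate, so 9 is racemic, and this centre becomes sp2 in step 6. Regioselectivity is not needed because the two aryne carbons of 8 are equivalent, each flanked by one C–Br. The selectivity that is needed is ring closure ahead of bromide loss or external protonation of the ortho-bromoaryl anion, which the proximity of the acceptor, the inductive stabilisation of the anion by the neighbouring bromine and slow aryne generation in dilute THF at 23 °C should secure.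

Step 5
Reactants: 9 1-tert-butyl 2-methyl 4,7-dibromoindoline-1,2-dicarboxylate (racemic)
Product: 10 methyl 4,7-dibromoindoline-2-carboxylate (racemic)
Conditions: CF3CO2H, CH2Cl2, 0 → 23 °C; NaHCO3 aq work-up
Reagents that add atoms: none
Why: Acidolysis of a tert-butyl carbamate with loss of isobutene and CO2, to which the methyl ester and the aryl bromides are inert.

Step 6
Reactants: 10 methyl 4,7-dibromoindoline-2-carboxylate (racemic)
Product: 11 methyl 4,7-dibromo-1H-indole-2-carboxylate
Conditions: DDQ (1.2 equiv), toluene, 23 → 60 °C
Reagents that add atoms: none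
Why: Quinone dehydrogenation of an N–H indoline to the indole, driven by aromatisation of the pyrrole ring, which also removes the C2 stereocentre.

Step 7
Reactants: 11 methyl 4,7-dibromo-1H-indole-2-carboxylate
Product: 12 methyl 4,7-dibromo-3-chloro-1H-indole-2-carboxylate
Conditions: NCS (1.1 equiv), DMF, 23 → 45 °C
Reagents that add atoms: N-chlorosuccinimide, O=C1CCC(=O)N1Cl
Why: Electrophilic aromatic chlorination at C3, the only free and the most nucleophilic carbon of the pyrrole ring, while the ester and the two bromines deactivate C5 and C6 against further halogenation.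

Step 8
Reactants: 12 methyl 4,7-dibromo-3-chloro-1H-indole-2-carboxylate
Product: 13 4,7-dibromo-3-chloro-1H-indole-2-carboxylic acid
Conditions: LiOH·H2O (3 equiv), THF/MeOH/H2O, 23 °C; then 1 M HCl
Reagents that add atoms: lithium hydroxide, [Li+].[OH-]
Why: Saponification of a methyl ester by acyl substitution with hydroxide, under which the C3–Cl and the aryl C–Br bonds should be stable.

Step 9
Reactants: 13 4,7-dibromo-3-chloro-1H-indole-2-carboxylic acid
Product: 14 2,4,7-tribromo-3-chloro-1H-indole
Conditions: NBS (1.05 equiv), DMF, 0 → 23 °C, dark
Reagents that add atoms: N-bromosuccinimide, O=C1CCC(=O)N1Br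
Why: Electrophilic ipso-bromodecarboxylation of a 3-haloindole-2-carboxylic acid with an N-halosuccinimide, in which, with C3 blocked, bromine is delivered to C2 and the cationic intermediate regains aromaticity by losing CO2.

**Compound list**
1 | 2,5-dibromophenol | Oc1cc(Br)ccc1Br | starting material
2 | (2,5-dibromophenoxy)trimethylsilane | C[Si](C)(C)Oc1cc(Br)ccc1Br | intermediate
3 | [3,6-dibromo-2-(trimethylsilyloxy)phenyl]lithium | [Li]c1c(Br)ccc(Br)c1O[Si](C)(C)C | intermediate (not isolated)
4 | lithium 3,6-dibromo-2-(trimethylsilyl)phenoxide | [Li+].[O-]c1c(Br)ccc(Br)c1[Si](C)(C)C | intermediate (not isolated)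
5 | 3,6-dibromo-2-(trimethylsilyl)phenol | Oc1c(Br)ccc(Br)c1[Si](C)(C)C | intermediate
6 | 3,6-dibromo-2-(trimethylsilyl)phenyl trifluoromethanesulfonate | C[Si](C)(C)c1c(Br)ccc(Br)c1OS(=O)(=O)C(F)(F)F | intermediate
7 | methyl 2-[(tert-butoxycarbonyl)amino]acrylate | COC(=O)C(=C)NC(=O)OC(C)(C)C | starting material
8 | 3,6-dibromobenzyne (1,4-dibromo-2,3-didehydrobenzene) | BrC1=CC=C(Br)C#C1 | intermediate (not isolated)
9 | 1-tert-butyl 2-methyl 4,7-dibromoindoline-1,2-dicarboxylate (racemic) | COC(=O)C1Cc2c(Br)ccc(Br)c2N1C(=O)OC(C)(C)C | intermediate
10 | methyl 4,7-dibromoindoline-2-carboxylate (racemic) | COC(=O)C1Cc2c(Br)ccc(Br)c2N1 | intermediate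
11 | methyl 4,7-dibromo-1H-indole-2-carboxylate | COC(=O)c1cc2c(Br)ccc(Br)c2[nH]1 | intermediate
12 | methyl 4,7-dibromo-3-chloro-1H-indole-2-carboxylate | COC(=O)c1[nH]c2c(Br)ccc(Br)c2c1Cl | intermediate
13 | 4,7-dibromo-3-chloro-1H-indole-2-carboxylic acid | OC(=O)c1[nH]c2c(Br)ccc(Br)c2c1Cl | intermediate
14 | 2,4,7-tribromo-3-chloro-1H-indole | Clc1c(Br)[nH]c2c(Br)ccc(Br)c12 | target

**Step count**
Total steps: 9. Longest linear sequence: 9 steps (1 → 14); 7 is bought and enters at step 4.

**Steps most likely to fail, with fallbacks**

1. Step 4. The ortho-bromoaryl anion formed after N-arylation may lose bromide (a second aryne and oligomers) or be protonated before it closes the ring, leaving an uncyclised N-aryl enamide. The fallback sets out from 6 and comes back at 11, so that steps 5 and 6 are not needed. It uses the aryne only for the N–aryl bond and closes the ring by a Fischer indolisation. Methyl pyruvate is condensed with 4-methylbenzenesulfonohydrazide (MeOH, 23 °C) to methyl 2-[2-(4-methylbenzenesulfonyl)hydrazinylidene]propanoate F1. Silyl triflate 6 is then treated with CsF in MeCN at 23 °C in the presence of this hydrazone, so that aryne 8 is N-arylated at the sulfonamide nitrogen and the aryl anion is quenched at once by the acidic N–H, which should give methyl 2-[2-(2,5-dibromophenyl)-2-(4-methylbenzenesulfonyl)hydrazinylidene]propanoate F2. BF3·OEt2 in MeCN at reflux should bring about the [3,3] shift and cyclisation onto the only free ortho position, to methyl 4,7-dibromo-1-(4-methylbenzenesulfonyl)-1H-indole-2-carboxylate F3. Cs2CO3 in THF/MeOH then removes the sulfonyl group to give 11.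

2. Step 9. Attack of the brominating agent at the hindered, electron-poor C2 may be slow, so that oxidation of the C2–C3 bond or bromination of the benzo ring competes with the ipso exchange. The fallback sets out from 13 and comes back at 14 and separates the two events. Protodecarboxylation with Ag2CO3 (catalytic) and AcOH in DMSO at 120 °C should give 4,7-dibromo-3-chloro-1H-indole F4. Its free C2 position is then brominated with NBS in CH2Cl2 at 0 °C, the established way from 3-chloroindoles to 2-bromo-3-chloroindoles, to give 14.

3. Step 2. The ortho-bromoaryllithium may eliminate LiBr (aryne formation) or let a bromine migrate before the silyl group shifts. The fallback sets out from 1 and comes back at 5 and replaces the silyl migration by trapping with an external silyl chloride that is already present. Phenol 1 is protected with chloromethyl methyl ether and iPr2NEt in CH2Cl2 as 1,4-dibromo-2-(methoxymethoxy)benzene F5. LiN(iPr)2 is added to a mixture of this ether and Me3SiCl in THF at −78 °C, so that the aryllithium is silylated as soon as it forms, giving [3,6-dibromo-2-(methoxymethoxy)phenyl]trimethylsilane F6. HCl in MeOH at 23 °C cleaves the acetal to give 5.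

**Further compounds**
F1 | step 4 | methyl 2-[2-(4-methylbenzenesulfonyl)hydrazinylidene]propanoate | COC(=O)C(C)=NNS(=O)(=O)c1ccc(C)cc1
F2 | step 4 | methyl 2-[2-(2,5-dibromophenyl)-2-(4-methylbenzenesulfonyl)hydrazinylidene]propanoate | COC(=O)C(C)=NN(c1cc(Br)ccc1Br)S(=O)(=O)c1ccc(C)cc1
F3 | step 4 | methyl 4,7-dibromo-1-(4-methylbenzenesulfonyl)-1H-indole-2-carboxylate | COC(=O)c1cc2c(Br)ccc(Br)c2n1S(=O)(=O)c1ccc(C)cc1
F4 | step 9 | 4,7-dibromo-3-chloro-1H-indole | Clc1c[nH]c2c(Br)ccc(Br)c12
F5 | step 2 | 1,4-dibromo-2-(methoxymethoxy)benzene | COCOc1cc(Br)ccc1Br
F6 | step 2 | [3,6-dibromo-2-(methoxymethoxy)phenyl]trimethylsilane | COCOc1c(Br)ccc(Br)c1[Si](C)(C)C
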